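**Retrosynthetic overview**
Labels: C1 = CH(OAc) bridge, C2 = methyl bridgehead, C3H2, C4=C5(CHO), C6 = formyl bridgehead, C7 (side chain; C10 = its CH(CH3) carbon), C8, C9; ring A = C1–C6, ring B = C1, C2, C9, C8, C7, C6.
Feature: ring A is a cyclohexene whose C6 is tied back to C2 by C7–C8–C9, the pattern of a type 2 intramolecular Diels–Alder adduct. Cutting C1–C2 and C3–C4 opens rings A and B together to a triene (diene C1=C6–C5=C4 with OTBS on C1 and C5, dienophile C2=C3 as an (E)-vinyl sulfone).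
After the cycloaddition: the C5=C6 bridgehead enol silane takes up the C6 formyl carbon as CH(OMe)2, sulfinate is eliminated, the enone is reduced and triflated, C5 is formylated, and C1–OTBS becomes OAc.
Triene: (R)-citronellal plus methyl vinyl ketone (organocatalytic Michael addition, sets C7), aldehyde to C6=C5 enol ether, ketone to vinyl sulfone, C1 added at C6 with orthoformate, double silylation.

Key step: step 7

Assumption: the sense of induction in step 1 follows the usual steric-shielding model for α,α-diarylprolinol ethers; if it were the opposite, the (R)-catalyst would be used.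

Step 1
Reactants: 1 (R)-citronellal; 2 methyl vinyl ketone
Product: 3 (2S,3R)-3,7-dimethyl-2-(3-oxobutyl)oct-6-enal
Conditions: (S)-2-[methoxy(diphenyl)methyl]pyrrolidine (5 mol %), ethyl 3,4-dihydroxybenzoate (20 mol %), neat, 4 °C
Reagents that add atoms: none
Why: Enamine-catalysed Michael addition in which the (E)-enamine of 1 adds to 2 through the face remote from the CPh2OMe group, so that the catalyst and not the remote C10 centre sets C7 as S, and the α-branched product is not enolised again.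

Step 2
Reactants: 4 1,1-dimethoxyethane; 5 acetyl chloride; 6 triphenylphosphine
Product: 8 (1-methoxyethyl)triphenylphosphonium chloride, via 1-chloro-1-methoxyethane 7 (not isolated)
Conditions: ZnBr2 (1 mol %), toluene, 0 °C → rt; then PPh3, toluene, rt → 50 °C
Reagents that add atoms: none
Why: Cleavage of the acetal by the acyl chloride gives the α-chloro ether, which alkylates the phosphine at its oxocarbenium-stabilised carbon to give the phosphonium salt (no stereocentre is carried on).

Step 3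
Reactants: 3 (2S,3R)-3,7-dimethyl-2-(3-oxobutyl)oct-6-enal; 8 (1-methoxyethyl)triphenylphosphonium chloride
Product: 10 (5S,6R)-5-(2-methoxyprop-1-en-1-yl)-6,10-dimethylundec-9-en-2-one (E/Z mixture), via (1-methoxyethylidene)triphenylphosphorane 9 (not isolated)
Conditions: 8, KN(SiMe3)2, THF, −78 → −40 °C; then 3, −78 → 0 °C
Reagents that add atoms: none
Why: Wittig olefination in which the non-stabilised α-alkoxy ylide should take the aldehyde well before the methyl ketone at low temperature, which stores the future C5 ketone as a C6=C5 enol ether and leaves C7 untouched (both enol ether isomers serve).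

Step 4
Reactants: 10 (5S,6R)-5-(2-methoxyprop-1-en-1-yl)-6,10-dimethylundec-9-en-2-one; 11 diethyl [(phenylsulfonyl)methyl]phosphonate
Product: 13 (1E,5S,6R)-5-(2-methoxyprop-1-en-1-yl)-2,6,10-trimethyl-1-(phenylsulfonyl)undeca-1,9-diene, via lithiated phosphonate 12 (not isolated)
Conditions: 11 (1.2 equiv), n-BuLi (1.15 equiv), THF, −78 °C; then 10, −78 °C → rt; E isomer separated on silica
Reagents that add atoms: none
Why: Horner–Wadsworth–Emmons olefination of the methyl ketone, in which the sulfonyl group should end trans to the larger CH2 substituent (E) and a slight deficit of base avoids isomerisation to the allyl sulfone.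

Step 5
Reactants: 13 (1E,5S,6R)-5-(2-methoxyprop-1-en-1-yl)-2,6,10-trimethyl-1-(phenylsulfonyl)undeca-1,9-diene
Product: 15 (1E,5S,6R)-5-[(1Z)-1-hydroxy-3-oxobut-1-en-2-yl]-2,6,10-trimethyl-1-(phenylsulfonyl)undeca-1,9-diene (enol form of the C1 aldehyde/C5 ketone), via tetramethoxy bis-acetal 14 (not isolated)
Conditions: HC(OMe)3, BF3·OEt2 (0.1 equiv), CH2Cl2, −78 → −30 °C; then 1 M aq. HCl, THF, rt
Reagents that add atoms: trimethyl orthoformate, COC(OC)OC; water, O
Why: Lewis-acid-mediated addition of the dimethoxycarbenium ion to the enol ether (Mukaiyama-type acetal addition) can only occur at its β-carbon C6, so C1 is attached regiospecifically there, and mild aqueous acid then frees the 1,3-dicarbonyl compound, which rests as its chelated enol.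

Step 6
Reactants: 15 (1E,5S,6R)-5-[(1Z)-1-hydroxy-3-oxobut-1-en-2-yl]-2,6,10-trimethyl-1-(phenylsulfonyl)undeca-1,9-diene
Product: 17 (1E,5S,6R)-5-[(1E)-1,3-bis(tert-butyldimethylsilyloxy)buta-1,3-dien-2-yl]-2,6,10-trimethyl-1-(phenylsulfonyl)undeca-1,9-diene, via mono-silylated enone 16 (not isolated)
Conditions: TBSOTf (2.4 equiv), Et3N (4 equiv), Et2O, 0 °C → rt; filtration through Et3N-deactivated silica
Reagents that add atoms: tert-butyldimethylsilyl triflate, CC(C)(C)[Si](C)(C)OS(=O)(=O)C(F)(F)F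
Why: Soft enolisation in which O-silylation of the enol gives a push–pull alkene that should settle as the E isomer (silyloxy trans to acetyl, outside in the later diene) and a second silylation of the methyl ketone toward C4 gives the 2-silyloxy diene, as in the usual preparation of 1,3-dioxygenated dienes.

Step 7
Reactants: 17 (1E,5S,6R)-5-[(1E)-1,3-bis(tert-butyldimethylsilyloxy)buta-1,3-dien-2-yl]-2,6,10-trimethyl-1-(phenylsulfonyl)undeca-1,9-diene
Product: 18 bicyclo[3.3.1]non-1-ene adduct: C1–OTBS syn to ring B, C2 methyl, C3–SO2Ph cis to the C2 methyl, C5–OTBS on the C5=C6 bridgehead double bond, C7 side chain anti to C1–OTBS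
Conditions: degassed 1,2-dichlorobenzene (0.005 M), BHT (0.1 equiv), N,O-bis(trimethylsilyl)acetamide (0.2 equiv), silanised sealed tube, 220 °C
Reagents that add atoms: none
Why: Proposed new method: a thermal, concerted but asynchronous [4+2] cycloaddition (type 2 intramolecular Diels–Alder reaction) that bonds C1 to C2 and C4 to C3 and leaves the twisted C5=C6 enol silane; the closest known reactions are thermal type 2 cycloadditions of 2-substituted butadienes carrying a three-atom tether, which give bicyclo[3.3.1]non-1-enes, and intermolecular cycloadditions of 1,3-dioxygenated dienes with vinyl sulfones. Ring A closes as the cyclohexene of the cycloaddition and ring B as the ring that the tether C7–C8–C9 completes through the new C1–C2 bond; with three tether atoms only this 1,3-bridged mode can be reached, so the tether fixes the regiochemistry against the diene polarisation (which alone would pair C4 with C2), and the sulfone serves only to lower the dienophile LUMO. C2 is set because C9 must pass under the diene (endo), which leaves the methyl group exo; C1 is set by the (E) geometry of the enol silane, whose outside OTBS group ends cis to C9 on ring A, that is over ring B; C3 follows from the (E)-vinyl sulfone (sulfonyl exo, cis to the C2 methyl group) and is lost again in step 9. The step needs facial selectivity relative to C7: in the chair-like arrangement of the tether the C7–H bond takes the place next to the outside C1–OTBS group (1,3-allylic strain) and the side chain the equatorial place, which gives the C7/C1/C2 relationship of 26. Any (Z)-enol silane cannot adopt the reactive s-cis geometry and does not cyclise.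

Step 8
Reactants: 18 bicyclo[3.3.1]non-1-ene adduct
Product: 19 bicyclic C5 ketone with C6–CH(OMe)2 and C3–SO2Ph (C1–OTBS, C2, C7 as in 18)
Conditions: HC(OMe)3 (3 equiv), Me3SiOTf (10 mol %), 2,6-di-tert-butyl-4-methylpyridine (0.3 equiv), CH2Cl2, −78 °C
Reagents that add atoms: trimethyl orthoformate, COC(OC)OC
Why: Mukaiyama reaction of the enol silane with the dimethoxycarbenium ion, in which the twisted, electron-rich C5=C6 bond can be attacked only on its outer face, so that C6 becomes a quaternary bridgehead of the configuration the bicycle dictates and the C5 ketone is released, the hindered pyridine holding back protodesilylation.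

Step 9
Reactants: 19 bicyclic C5 ketone with C6–CH(OMe)2 and C3–SO2Ph
Product: 20 bicyclic enone: C3=C4–C5=O, C6–CH(OMe)2, C1–OTBS
Conditions: DBU (1.5 equiv), CH2Cl2, 0 °C → rt
Reagents that add atoms: none
Why: E1cB elimination in which the C4 enolate of the β-sulfonyl ketone expels benzenesulfinate to give the C3=C4 enone, with loss of the C3 stereocentre.

Step 10
Reactants: 20 bicyclic enone
Product: 22 bicyclic enol triflate: C4=C5(OTf); C6–CH(OMe)2; C1–OTBS, via lithium enolate 21 (not isolated)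
Conditions: LiBH(s-Bu)3 (1.1 equiv), THF, −78 °C; then N-(5-chloropyridin-2-yl)bis(trifluoromethanesulfonimide), −78 → 0 °C
Reagents that add atoms: N-(5-chloropyridin-2-yl)-1,1,1-trifluoro-N-(trifluoromethylsulfonyl)methanesulfonamide, O=S(=O)(N(c1ccc(Cl)cn1)S(=O)(=O)C(F)(F)F)C(F)(F)F
Why: Conjugate reduction with enolate trapping, in which the bulky hydride should add to the unsubstituted β-carbon C3 (the C5 carbonyl is shielded by quaternary C6) and the regiodefined C4=C5 enolate is O-triflated.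

Step 11
Reactants: 22 bicyclic enol triflate
Product: 23 bicyclic alcohol: C1–OH, C4=C5(OTf), C6–CH(OMe)2
Conditions: HF·pyridine, excess pyridine, THF, 0 → 40 °C
Reagents that add atoms: none
Why: Fluoride-mediated cleavage of the hindered C1 silyl ether under buffered acidic conditions, which forms no alkoxide that could attack the triflate and should leave the dimethyl acetal and the trisubstituted alkene alone.

Step 12
Reactants: 23 bicyclic alcohol
Product: 24 bicyclic acetate: C1–OAc, C4=C5(OTf), C6–CH(OMe)2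
Conditions: Ac2O, DMAP, Et3N, CH2Cl2, rt → 40 °C
Reagents that add atoms: acetic anhydride, CC(=O)OC(C)=O
Why: DMAP-catalysed acylation of the hindered secondary alcohol, done before either aldehyde is free so that no retro-aldol cleavage of the C1–C6 bond can intervene.

Step 13
Reactants: 24 bicyclic acetate
Product: 25 bicyclic enal: C4=C5(CHO), C6–CH(OMe)2, C1–OAc
Conditions: Pd(OAc)2 (5 mol %), Ph2P(CH2)3PPh2 (5 mol %), CO (1 atm), Et3SiH (2 equiv), Et3N, DMF, 70 °C
Reagents that add atoms: carbon monoxide, [C-]#[O+]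
Why: Palladium-catalysed reductive carbonylation (formylation) of the vinyl triflate by oxidative addition of zerovalent palladium, CO insertion and hydride transfer from the silane, which tolerates the acetate, the acetal and the trisubstituted alkene.

Step 14
Reactants: 25 bicyclic enal
Product: 26 (1R,5R,8S,9R)-1,2-diformyl-5-methyl-8-[(2R)-6-methylhept-5-en-2-yl]bicyclo[3.3.1]non-2-en-9-yl acetate (CNP0299929.2)
Conditions: 1 M aq. HCl, THF, 0 °C → rt
Reagents that add atoms: water, O
Why: Acid-catalysed acetal hydrolysis frees the C6 aldehyde, and because C6 is quaternary neither epimerisation nor β-elimination of the acetate is possible.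

**Compound list**
1 | (R)-citronellal, (3R)-3,7-dimethyloct-6-enal | O=CC[C@H](C)CCC=C(C)C | starting material
2 | methyl vinyl ketone | CC(=O)C=C | starting material
3 | (2S,3R)-3,7-dimethyl-2-(3-oxobutyl)oct-6-enal | O=C[C@H]([C@H](C)CCC=C(C)C)CCC(C)=O | intermediate
4 | 1,1-dimethoxyethane | CC(OC)OC | starting material
5 | acetyl chloride | CC(=O)Cl | starting material
6 | triphenylphosphine | c1ccc(cc1)P(c1ccccc1)c1ccccc1 | starting material
7 | 1-chloro-1-methoxyethane (racemic) | COC(C)Cl | intermediate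
8 | (1-methoxyethyl)triphenylphosphonium chloride | COC(C)[P+](c1ccccc1)(c1ccccc1)c1ccccc1.[Cl-] | intermediate
9 | (1-methoxyethylidene)triphenylphosphorane | COC(C)=P(c1ccccc1)(c1ccccc1)c1ccccc1 | intermediate
10 | (5S,6R)-5-(2-methoxyprop-1-en-1-yl)-6,10-dimethylundec-9-en-2-one (E/Z mixture at the enol ether) | COC(C)=C[C@H]([C@H](C)CCC=C(C)C)CCC(C)=O | intermediate
11 | diethyl [(phenylsulfonyl)methyl]phosphonate | CCOP(=O)(CS(=O)(=O)c1ccccc1)OCC | starting material
12 | diethyl [lithio(phenylsulfonyl)methyl]phosphonate | [Li+].CCOP(=O)([CH-]S(=O)(=O)c1ccccc1)OCC | intermediate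
13 | (1E,5S,6R)-5-(2-methoxyprop-1-en-1-yl)-2,6,10-trimethyl-1-(phenylsulfonyl)undeca-1,9-diene | COC(C)=C[C@H]([C@H](C)CCC=C(C)C)CC/C(C)=C/S(=O)(=O)c1ccccc1 | intermediate
14 | (1E,5S,6R)-2,6,10-trimethyl-1-(phenylsulfonyl)-5-(1,1,3,3-tetramethoxybutan-2-yl)undeca-1,9-diene (both epimers at C6) | COC(OC)C(C(C)(OC)OC)[C@H]([C@H](C)CCC=C(C)C)CC/C(C)=C/S(=O)(=O)c1ccccc1 | intermediate
15 | (1E,5S,6R)-5-[(1Z)-1-hydroxy-3-oxobut-1-en-2-yl]-2,6,10-trimethyl-1-(phenylsulfonyl)undeca-1,9-diene | O/C=C(\C(C)=O)[C@H]([C@H](C)CCC=C(C)C)CC/C(C)=C/S(=O)(=O)c1ccccc1 | intermediate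
16 | (1E,5S,6R)-5-[(1E)-1-(tert-butyldimethylsilyloxy)-3-oxobut-1-en-2-yl]-2,6,10-trimethyl-1-(phenylsulfonyl)undeca-1,9-diene | CC(=O)/C(=C/O[Si](C)(C)C(C)(C)C)[C@H]([C@H](C)CCC=C(C)C)CC/C(C)=C/S(=O)(=O)c1ccccc1 | intermediate
17 | (1E,5S,6R)-5-[(1E)-1,3-bis(tert-butyldimethylsilyloxy)buta-1,3-dien-2-yl]-2,6,10-trimethyl-1-(phenylsulfonyl)undeca-1,9-diene | C=C(O[Si](C)(C)C(C)(C)C)/C(=C/O[Si](C)(C)C(C)(C)C)[C@H]([C@H](C)CCC=C(C)C)CC/C(C)=C/S(=O)(=O)c1ccccc1 | intermediate
18 | 2,9-bis(tert-butyldimethylsilyloxy)-5-methyl-8-[(2R)-6-methylhept-5-en-2-yl]-4-(phenylsulfonyl)bicyclo[3.3.1]non-1-ene; route labels: C1–OTBS syn to ring B, C3–SO2Ph cis to C2 methyl, C7 chain anti to C1–OTBS | CC(C)(C)[Si](C)(C)O[C@@H]1[C@@]2(C)[C@@H](S(=O)(=O)c3ccccc3)CC(O[Si](C)(C)C(C)(C)C)=C1[C@H]([C@H](C)CCC=C(C)C)CC2 | intermediate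
19 | bicyclic C5 ketone: C6–CH(OMe)2, C3–SO2Ph, C1–OTBS (centres as in 18, C6 as in 26) | CC(C)(C)[Si](C)(C)O[C@@H]1[C@@]2(C)[C@@H](S(=O)(=O)c3ccccc3)CC(=O)[C@]1(C(OC)OC)[C@H]([C@H](C)CCC=C(C)C)CC2 | intermediate
20 | bicyclic enone: C3=C4–C5=O, C6–CH(OMe)2, C1–OTBS | CC(C)(C)[Si](C)(C)O[C@@H]1[C@@]2(C)C=CC(=O)[C@]1(C(OC)OC)[C@H]([C@H](C)CCC=C(C)C)CC2 | intermediate
21 | lithium C4=C5 enolate of the reduced enone | [Li+].CC(C)(C)[Si](C)(C)O[C@@H]1[C@@]2(C)CC=C([O-])[C@]1(C(OC)OC)[C@H]([C@H](C)CCC=C(C)C)CC2 | intermediate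
22 | bicyclic enol triflate: C4=C5(OTf), C6–CH(OMe)2, C1–OTBS | CC(C)(C)[Si](C)(C)O[C@@H]1[C@@]2(C)CC=C(OS(=O)(=O)C(F)(F)F)[C@]1(C(OC)OC)[C@H]([C@H](C)CCC=C(C)C)CC2 | intermediate
23 | bicyclic alcohol: C1–OH, C4=C5(OTf), C6–CH(OMe)2 | O[C@@H]1[C@@]2(C)CC=C(OS(=O)(=O)C(F)(F)F)[C@]1(C(OC)OC)[C@H]([C@H](C)CCC=C(C)C)CC2 | intermediate
24 | bicyclic acetate: C1–OAc, C4=C5(OTf), C6–CH(OMe)2 | CC(=O)O[C@@H]1[C@@]2(C)CC=C(OS(=O)(=O)C(F)(F)F)[C@]1(C(OC)OC)[C@H]([C@H](C)CCC=C(C)C)CC2 | intermediate
25 | bicyclic enal: C4=C5(CHO), C6–CH(OMe)2, C1–OAc | CC(=O)O[C@@H]1[C@@]2(C)CC=C(C=O)[C@]1(C(OC)OC)[C@H]([C@H](C)CCC=C(C)C)CC2 | intermediate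
26 | (1R,5R,8S,9R)-1,2-diformyl-5-methyl-8-[(2R)-6-methylhept-5-en-2-yl]bicyclo[3.3.1]non-2-en-9-yl acetate | CC(=O)O[C@@H]1[C@@]2(C)CC=C(C=O)[C@]1(C=O)[C@H]([C@H](C)CCC=C(C)C)CC2 | target

**Step count**
Total: 14 steps. Longest linear sequence: 13 steps (steps 1 and 3–14; step 2 is a side branch).

**Three steps most likely to fail**

1. Step 7. The cycloaddition may be too slow (three-atom tether, trisubstituted dienophile, regiochemistry opposed to the diene polarisation), so that desilylation, sulfone isomerisation or oligomerisation takes over, or the wrong face of the diene may react. Fallback from 1, back to the route at 22, with known reaction types only. Enamine-catalysed α-hydroxymethylation of 1 (aqueous CH2O, (S)-2-[diphenyl(trimethylsilyloxy)methyl]pyrrolidine) gives the hydroxy aldehyde F1, and t-BuPh2SiCl/imidazole gives the silyl ether F2. Wittig reaction with ylide 9 gives the enol ether F3. HC(OMe)3/BF3·OEt2 gives the bis-acetal F4, and aqueous HCl gives the enolised keto aldehyde F5. TBSOTf/Et3N gives the diene F6. An intermolecular Diels–Alder reaction with methacrolein (toluene, 80 °C) gives the cyclohexene F7; this cycloaddition is polarity-matched (C4 bonds to the CH2 terminus, the formyl-bearing carbon becomes C2 and the formyl carbon C9), endo, and expected anti to the larger C7 substituent. A Mukaiyama reaction with HC(OMe)3/Me3SiOTf, trans to C1–OTBS, gives the ring A ketone F8. Bu4NF/AcOH frees the primary alcohol F9, and I2/PPh3/imidazole gives the iodide F10. PPh3 in MeCN gives the phosphonium iodide F11. An intramolecular Wittig reaction (KN(SiMe3)2, high dilution) closes ring B as the bicyclic alkene F12. Diimide (potassium azodicarboxylate, AcOH) reduces the disubstituted C8=C9 bond to give the bicyclic ketone F13. KN(SiMe3)2 and the triflimide of step 10 then give 22.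

2. Step 8. The strained enol silane may be protodesilylated, or the bulky dimethoxycarbenium ion may fail to bond to the bridgehead carbon. Fallback from 18, back to the route at 19: the small iminium electrophile (chloromethylene)dimethyliminium chloride (CH2Cl2, −40 → 0 °C, then aqueous NaOAc) formylates C6 to give the keto aldehyde F14, which is protected separately (HC(OMe)3, pyridinium p-toluenesulfonate, MeOH) to give 19.

3. Step 3. The ylide may attack the methyl ketone, or the branched aldehyde may be enolised with loss of configuration at C7 during a slow olefination. Fallback from 3, back to the route at 13: the aldehyde is masked first (HC(OMe)3, CeCl3·7H2O, MeOH) as the keto acetal F15. The ketone is then olefinated with 11/n-BuLi to give the vinyl sulfone acetal F16. Aqueous oxalic acid/THF frees the aldehyde F17, which now meets ylide 9 with no competing carbonyl group and gives 13.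

**Further compounds**
F1 | step 7 | (2R,3R)-2-(hydroxymethyl)-3,7-dimethyloct-6-enal | O=C[C@H]([C@H](C)CCC=C(C)C)CO
F2 | step 7 | (2R,3R)-2-[(tert-butyldiphenylsilyloxy)methyl]-3,7-dimethyloct-6-enal | O=C[C@H]([C@H](C)CCC=C(C)C)CO[Si](c1ccccc1)(c1ccccc1)C(C)(C)C
F3 | step 7 | tert-butyl{[(2S,3R)-2-(2-methoxyprop-1-en-1-yl)-3,7-dimethyloct-6-en-1-yl]oxy}diphenylsilane | COC(C)=C[C@H]([C@H](C)CCC=C(C)C)CO[Si](c1ccccc1)(c1ccccc1)C(C)(C)C
F4 | step 7 | bis-acetal analogue of 14 with C8 = CH2OSiPh2t-Bu | COC(OC)C(C(C)(OC)OC)[C@H]([C@H](C)CCC=C(C)C)CO[Si](c1ccccc1)(c1ccccc1)C(C)(C)C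
F5 | step 7 | enolised keto aldehyde analogue of 15 with C8 = CH2OSiPh2t-Bu | O/C=C(\C(C)=O)[C@H]([C@H](C)CCC=C(C)C)CO[Si](c1ccccc1)(c1ccccc1)C(C)(C)C
F6 | step 7 | (E)-1,3-bis(TBS-oxy)diene analogue of 17 with C8 = CH2OSiPh2t-Bu | C=C(O[Si](C)(C)C(C)(C)C)/C(=C/O[Si](C)(C)C(C)(C)C)[C@H]([C@H](C)CCC=C(C)C)CO[Si](c1ccccc1)(c1ccccc1)C(C)(C)C
F7 | step 7 | cyclohexene adduct: C1–OTBS, C2(CH3)(CHO), C5(OTBS)=C6, C7 chain with CH2OSiPh2t-Bu | CC(C)(C)[Si](C)(C)O[C@@H]1[C@](C)(C=O)CCC(O[Si](C)(C)C(C)(C)C)=C1[C@H]([C@H](C)CCC=C(C)C)CO[Si](c2ccccc2)(c2ccccc2)C(C)(C)C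
F8 | step 7 | ring A ketone: C5=O, C6–CH(OMe)2, C2–CHO, C1–OTBS, C8–OSiPh2t-Bu | CC(C)(C)[Si](C)(C)O[C@@H]1[C@](C)(C=O)CCC(=O)[C@]1(C(OC)OC)[C@H]([C@H](C)CCC=C(C)C)CO[Si](c2ccccc2)(c2ccccc2)C(C)(C)C
F9 | step 7 | primary alcohol from F8 (C8–OH) | CC(C)(C)[Si](C)(C)O[C@@H]1[C@](C)(C=O)CCC(=O)[C@]1(C(OC)OC)[C@H]([C@H](C)CCC=C(C)C)CO
F10 | step 7 | primary iodide from F9 (C8–I) | CC(C)(C)[Si](C)(C)O[C@@H]1[C@](C)(C=O)CCC(=O)[C@]1(C(OC)OC)[C@H]([C@H](C)CCC=C(C)C)CI
F11 | step 7 | triphenylphosphonium iodide from F10 | CC(C)(C)[Si](C)(C)O[C@@H]1[C@](C)(C=O)CCC(=O)[C@]1(C(OC)OC)[C@H]([C@H](C)CCC=C(C)C)C[P+](c2ccccc2)(c2ccccc2)c2ccccc2.[I-]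
F12 | step 7 | bicyclic alkene: C8=C9, C5=O, C6–CH(OMe)2, C1–OTBS | CC(C)(C)[Si](C)(C)O[C@@H]1[C@@]2(C)CCC(=O)[C@]1(C(OC)OC)[C@H]([C@H](C)CCC=C(C)C)C=C2
F13 | step 7 | bicyclic ketone: C5=O, C3H2, C4H2, C6–CH(OMe)2, C1–OTBS | CC(C)(C)[Si](C)(C)O[C@@H]1[C@@]2(C)CCC(=O)[C@]1(C(OC)OC)[C@H]([C@H](C)CCC=C(C)C)CC2
F14 | step 8 | bicyclic keto aldehyde: C5=O, C6–CHO, C3–SO2Ph, C1–OTBS | CC(C)(C)[Si](C)(C)O[C@@H]1[C@@]2(C)[C@@H](S(=O)(=O)c3ccccc3)CC(=O)[C@]1(C=O)[C@H]([C@H](C)CCC=C(C)C)CC2
F15 | step 3 | (5S,6R)-5-(dimethoxymethyl)-6,10-dimethylundec-9-en-2-one | COC(OC)[C@H]([C@H](C)CCC=C(C)C)CCC(C)=O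
F16 | step 3 | (1E,5S,6R)-5-(dimethoxymethyl)-2,6,10-trimethyl-1-(phenylsulfonyl)undeca-1,9-diene | COC(OC)[C@H]([C@H](C)CCC=C(C)C)CC/C(C)=C/S(=O)(=O)c1ccccc1
F17 | step 3 | (2S,3R)-3,7-dimethyl-2-[(3E)-3-methyl-4-(phenylsulfonyl)but-3-en-1-yl]oct-6-enal | O=C[C@H]([C@H](C)CCC=C(C)C)CC/C(C)=C/S(=O)(=O)c1ccccc1
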